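## Retrosynthetic overview

- Target ⇒ DMAP acylation of the primary alcohol of an (S)-epoxy alcohol. The aryl isovalerate is installed before the oxirane so that a free phenol never sits next to the epoxide.
- Oxirane (the only ring built for the target, closed in the second-to-last step) ⇒ Katsuki–Sharpless epoxidation of a 2-aryl allylic alcohol, which sets the single stereocentre.
- Allylic alcohol ⇒ i-Bu2AlH reduction of a 2-arylacrylate. Its =CH2 carbon ⇒ crossed aldol condensation of a tert-butyl arylacetate with formaldehyde (key C–C bond).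
- Arylacetate ⇒ Pd-catalysed coupling of doubly protected 4-bromo-3-hydroxybenzaldehyde with BrZnCH2CO2tBu. The benzene ring is bought; the 1,3-dioxolane is a temporary protecting ring (made in step 1, opened in step 6).

Assumption: BrZnCH2CO2tBu is used as the commercial 0.5 M ether solution, and paraformaldehyde is entered as its monomer formaldehyde.

## Route

Step 1
Reactants: 1 4-bromo-3-hydroxybenzaldehyde; 2 ethylene glycol
Product: 3 2-bromo-5-(1,3-dioxolan-2-yl)phenol
Conditions: 2 (3 equiv), pTsOH·H2O (5 mol%), toluene, reflux, Dean–Stark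
Reagents that add atoms: ethylene glycol OCCO
Why: Acid-catalysed acetalisation driven by azeotropic removal of water masks the aldehyde against the enolate and hydride chemistry that follows; the phenol is inert.

Step 2
Reactants: 3 2-bromo-5-(1,3-dioxolan-2-yl)phenol; 4 chloromethyl methyl ether
Product: 5 2-[4-bromo-3-(methoxymethoxy)phenyl]-1,3-dioxolane
Conditions: 4 (1.5 equiv), iPr2NEt (2 equiv), CH2Cl2, 0 °C to rt
Reagents that add atoms: chloromethyl methyl ether COCCl
Why: O-alkylation (Williamson-type) of the phenol gives a MOM ether that is stable to base, zinc enolates and hydride, and the basic medium leaves the dioxolane intact.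

Step 3
Reactants: 5 2-[4-bromo-3-(methoxymethoxy)phenyl]-1,3-dioxolane; 6 (2-tert-butoxy-2-oxoethyl)zinc bromide, BrZnCH2CO2tBu
Product: 7 tert-butyl 2-[4-(1,3-dioxolan-2-yl)-2-(methoxymethoxy)phenyl]acetate
Conditions: 6 (1.5 equiv), Pd2(dba)3 (2 mol%), XPhos (8 mol%), THF, 60 °C
Reagents that add atoms: (2-tert-butoxy-2-oxoethyl)zinc bromide CC(C)(C)OC(=O)C[Zn]Br
Why: Negishi-type coupling of a Reformatsky reagent (oxidative addition of the aryl bromide to zerovalent palladium, transmetalation from zinc, reductive elimination) under near-neutral conditions that acetal and MOM ether tolerate.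

Step 4
Reactants: 7 tert-butyl 2-[4-(1,3-dioxolan-2-yl)-2-(methoxymethoxy)phenyl]acetate; 8 formaldehyde (as paraformaldehyde)
Product: 10 tert-butyl 2-[4-(1,3-dioxolan-2-yl)-2-(methoxymethoxy)phenyl]prop-2-enoate, via racemic beta-hydroxy ester 9 (not isolated)
Conditions: (CH2O)n (3 equiv), K2CO3 (3 equiv), Bu4NI (10 mol%), toluene, 80 °C
Reagents that add atoms: formaldehyde C=O
Why: Intermolecular crossed aldol addition of the arylacetate enolate to non-enolisable formaldehyde followed by E1cB dehydration (aldol condensation) forms the Cα–CH2 bond; the stereocentre of 9 is racemic and disappears on dehydration.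

Step 5
Reactants: 10 tert-butyl 2-[4-(1,3-dioxolan-2-yl)-2-(methoxymethoxy)phenyl]prop-2-enoate
Product: 11 2-[4-(1,3-dioxolan-2-yl)-2-(methoxymethoxy)phenyl]prop-2-en-1-ol
Conditions: i-Bu2AlH (2.5 equiv), CH2Cl2, −78 to 0 °C; aq KNaC4H4O6 work-up
Reagents that add atoms: none
Why: 1,2-Hydride reduction of the unsaturated ester by i-Bu2AlH gives the allylic alcohol without touching the alkene, acetal or MOM ether.

Step 6
Reactants: 11 2-[4-(1,3-dioxolan-2-yl)-2-(methoxymethoxy)phenyl]prop-2-en-1-ol
Product: 12 3-hydroxy-4-(3-hydroxyprop-1-en-2-yl)benzaldehyde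
Conditions: 3 M aq HCl–THF (1:2), 40 °C
Reagents that add atoms: water O
Why: Acid-catalysed acetal hydrolysis via oxocarbenium ions removes dioxolane and MOM ether in one operation on a substrate that carries no ester or epoxide; the electron-poor styrene and the primary allylic alcohol do not ionise under these conditions.

Step 7
Reactants: 12 3-hydroxy-4-(3-hydroxyprop-1-en-2-yl)benzaldehyde; 13 3-methylbutanoyl chloride (isovaleryl chloride)
Product: 14 5-formyl-2-(3-hydroxyprop-1-en-2-yl)phenyl 3-methylbutanoate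
Conditions: 13 (1.05 equiv), 1 M aq NaOH (1.2 equiv), Bu4NHSO4 (5 mol%), CH2Cl2, 0 °C, 15 min
Reagents that add atoms: 3-methylbutanoyl chloride CC(C)CC(=O)Cl
Why: Phase-transfer Schotten–Baumann acylation is chemoselective because only the phenol (pKa about 9) is deprotonated, and its ion pair is acylated far faster than the neutral primary alcohol.

Step 8
Reactants: 14 5-formyl-2-(3-hydroxyprop-1-en-2-yl)phenyl 3-methylbutanoate; 15 tert-butyl hydroperoxide
Product: 16 5-formyl-2-[(2S)-2-(hydroxymethyl)oxiran-2-yl]phenyl 3-methylbutanoate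
Conditions: Ti(OiPr)4 (10 mol%), L-(+)-DIPT (14 mol%), 15 (2 equiv, in decane), 4 Å MS, CH2Cl2, −20 °C; non-basic work-up (aq citric acid)
Reagents that add atoms: tert-butyl hydroperoxide CC(C)(C)OO
Why: Katsuki–Sharpless asymmetric epoxidation, in which allylic alkoxide and peroxide are held on the chiral titanium tartrate; the L-(+)-tartrate delivers oxygen to the face that gives the (S)-epoxy alcohol (same sense as (S)-2-methylglycidol from methallyl alcohol), the aldehyde and ester are tolerated, and the phenol is already masked.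

Step 9
Reactants: 16 5-formyl-2-[(2S)-2-(hydroxymethyl)oxiran-2-yl]phenyl 3-methylbutanoate; 17 3-methylbutanoic anhydride (isovaleric anhydride)
Product: 18 [(2R)-2-[4-formyl-2-(3-methylbutanoyloxy)phenyl]oxiran-2-yl]methyl 3-methylbutanoate
Conditions: 17 (1.5 equiv), Et3N (2 equiv), DMAP (5 mol%), CH2Cl2, 0 °C
Reagents that add atoms: 3-methylbutanoic anhydride CC(C)CC(=O)OC(=O)CC(C)C
Why: DMAP-catalysed acyl transfer esterifies the primary alcohol without chloride or strong base, so the epoxide is neither opened nor Payne-rearranged; no bond at the stereocentre changes, and the descriptor becomes R only because CH2O-acyl now outranks the ring CH2.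

## Compound list

1 | 4-bromo-3-hydroxybenzaldehyde | O=Cc1ccc(Br)c(O)c1 | starting material
2 | ethylene glycol | OCCO | starting material
3 | 2-bromo-5-(1,3-dioxolan-2-yl)phenol | Oc1cc(C2OCCO2)ccc1Br | intermediate
4 | chloromethyl methyl ether | COCCl | starting material
5 | 2-[4-bromo-3-(methoxymethoxy)phenyl]-1,3-dioxolane | COCOc1cc(C2OCCO2)ccc1Br | intermediate
6 | (2-tert-butoxy-2-oxoethyl)zinc bromide | CC(C)(C)OC(=O)C[Zn]Br | starting material
7 | tert-butyl 2-[4-(1,3-dioxolan-2-yl)-2-(methoxymethoxy)phenyl]acetate | COCOc1cc(C2OCCO2)ccc1CC(=O)OC(C)(C)C | intermediate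
8 | formaldehyde (used as paraformaldehyde) | C=O | starting material
9 | tert-butyl 2-[4-(1,3-dioxolan-2-yl)-2-(methoxymethoxy)phenyl]-3-hydroxypropanoate, racemic, not isolated | COCOc1cc(C2OCCO2)ccc1C(CO)C(=O)OC(C)(C)C | intermediate
10 | tert-butyl 2-[4-(1,3-dioxolan-2-yl)-2-(methoxymethoxy)phenyl]prop-2-enoate | COCOc1cc(C2OCCO2)ccc1C(=C)C(=O)OC(C)(C)C | intermediate
11 | 2-[4-(1,3-dioxolan-2-yl)-2-(methoxymethoxy)phenyl]prop-2-en-1-ol | COCOc1cc(C2OCCO2)ccc1C(=C)CO | intermediate
12 | 3-hydroxy-4-(3-hydroxyprop-1-en-2-yl)benzaldehyde | O=Cc1ccc(C(=C)CO)c(O)c1 | intermediate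
13 | 3-methylbutanoyl chloride | CC(C)CC(=O)Cl | starting material
14 | 5-formyl-2-(3-hydroxyprop-1-en-2-yl)phenyl 3-methylbutanoate | CC(C)CC(=O)Oc1cc(C=O)ccc1C(=C)CO | intermediate
15 | tert-butyl hydroperoxide | CC(C)(C)OO | starting material
16 | 5-formyl-2-[(2S)-2-(hydroxymethyl)oxiran-2-yl]phenyl 3-methylbutanoate | OC[C@@]1(c2ccc(C=O)cc2OC(=O)CC(C)C)CO1 | intermediate
17 | 3-methylbutanoic anhydride | CC(C)CC(=O)OC(=O)CC(C)C | starting material
18 | [(2R)-2-[4-formyl-2-(3-methylbutanoyloxy)phenyl]oxiran-2-yl]methyl 3-methylbutanoate | CC(C)CC(=O)OC[C@@]1(c2ccc(C=O)cc2OC(=O)CC(C)C)CO1 | target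

## Step count and risk

Total steps: 9. Longest linear sequence: 9 (fully linear from 1).

The three steps most likely to fail:

**Step 4 (aldol condensation).** The ortho-substituted, hindered tert-butyl ester may react slowly, and the enolate of 7 can add to the product acrylate. Fallback: setting out from 7, deprotonation with LiN(iPr)2 (THF, −78 °C) and trapping with [Me2N=CH2]I (Mannich reaction) gives the Mannich base tert-butyl 3-(dimethylamino)-2-[4-(1,3-dioxolan-2-yl)-2-(methoxymethoxy)phenyl]propanoate F1. MeI in CH2Cl2 quaternises it to {3-tert-butoxy-2-[4-(1,3-dioxolan-2-yl)-2-(methoxymethoxy)phenyl]-3-oxopropyl}trimethylammonium iodide F2. Stirring F2 with aq NaHCO3/CH2Cl2 eliminates trimethylamine (E1cB) and comes back to the route at 10.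

**Step 7 (selective phenol acylation).** Over-acylation of the primary alcohol or aryl-to-alkyl acyl migration would give mixtures. Fallback: setting out from 11, the alcohol is silylated (TBDPSCl, imidazole, DMF) to tert-butyl({2-[4-(1,3-dioxolan-2-yl)-2-(methoxymethoxy)phenyl]prop-2-en-1-yl}oxy)diphenylsilane F3. TFA/CH2Cl2/H2O at 0 °C to rt removes MOM ether and dioxolane but not the acid-stable TBDPS ether, giving 4-{3-[(tert-butyldiphenylsilyl)oxy]prop-1-en-2-yl}-3-hydroxybenzaldehyde F4. Acylation of the only free hydroxyl (13, Et3N, CH2Cl2, 0 °C) gives 2-{3-[(tert-butyldiphenylsilyl)oxy]prop-1-en-2-yl}-5-formylphenyl 3-methylbutanoate F5. HF·pyridine in THF/pyridine then cleaves the silyl ether without touching the aryl ester and comes back to the route at 14.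

**Step 8 (asymmetric epoxidation).** The neighbouring aryl ester may transfer its acyl group to the titanium-bound alkoxide and free a catalyst-poisoning phenol, and the electron-poor alkene reacts slowly. Fallback: setting out from 12, both hydroxyls are silylated (TBSCl, imidazole, DMF) to 3-[(tert-butyldimethylsilyl)oxy]-4-{3-[(tert-butyldimethylsilyl)oxy]prop-1-en-2-yl}benzaldehyde F6. AcOH/THF/H2O (3:1:1, rt) cleaves only the primary alkyl silyl ether and gives 3-[(tert-butyldimethylsilyl)oxy]-4-(3-hydroxyprop-1-en-2-yl)benzaldehyde F7. The same Ti(OiPr)4/L-(+)-DIPT/TBHP epoxidation, now on an ester-free substrate, gives 3-[(tert-butyldimethylsilyl)oxy]-4-[(2S)-2-(hydroxymethyl)oxiran-2-yl]benzaldehyde F8. Acylation with 17/Et3N/DMAP gives [(2R)-2-{2-[(tert-butyldimethylsilyl)oxy]-4-formylphenyl}oxiran-2-yl]methyl 3-methylbutanoate F9. Bu4NF (1.1 equiv) added at −40 °C to F9 in THF containing excess 17 releases the phenoxide, which is acylated in situ before it can attack the oxirane, and this comes back to the route at 18.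

## Further compounds

F1 | step 4 | tert-butyl 3-(dimethylamino)-2-[4-(1,3-dioxolan-2-yl)-2-(methoxymethoxy)phenyl]propanoate (racemic) | COCOc1cc(C2OCCO2)ccc1C(CN(C)C)C(=O)OC(C)(C)C
F2 | step 4 | {3-tert-butoxy-2-[4-(1,3-dioxolan-2-yl)-2-(methoxymethoxy)phenyl]-3-oxopropyl}trimethylammonium iodide (racemic) | COCOc1cc(C2OCCO2)ccc1C(C[N+](C)(C)C)C(=O)OC(C)(C)C.[I-]
F3 | step 7 | tert-butyl({2-[4-(1,3-dioxolan-2-yl)-2-(methoxymethoxy)phenyl]prop-2-en-1-yl}oxy)diphenylsilane | COCOc1cc(C2OCCO2)ccc1C(=C)CO[Si](c1ccccc1)(c1ccccc1)C(C)(C)C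
F4 | step 7 | 4-{3-[(tert-butyldiphenylsilyl)oxy]prop-1-en-2-yl}-3-hydroxybenzaldehyde | O=Cc1ccc(C(=C)CO[Si](c2ccccc2)(c2ccccc2)C(C)(C)C)c(O)c1
F5 | step 7 | 2-{3-[(tert-butyldiphenylsilyl)oxy]prop-1-en-2-yl}-5-formylphenyl 3-methylbutanoate | CC(C)CC(=O)Oc1cc(C=O)ccc1C(=C)CO[Si](c1ccccc1)(c1ccccc1)C(C)(C)C
F6 | step 8 | 3-[(tert-butyldimethylsilyl)oxy]-4-{3-[(tert-butyldimethylsilyl)oxy]prop-1-en-2-yl}benzaldehyde | O=Cc1ccc(C(=C)CO[Si](C)(C)C(C)(C)C)c(O[Si](C)(C)C(C)(C)C)c1
F7 | step 8 | 3-[(tert-butyldimethylsilyl)oxy]-4-(3-hydroxyprop-1-en-2-yl)benzaldehyde | O=Cc1ccc(C(=C)CO)c(O[Si](C)(C)C(C)(C)C)c1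
F8 | step 8 | 3-[(tert-butyldimethylsilyl)oxy]-4-[(2S)-2-(hydroxymethyl)oxiran-2-yl]benzaldehyde | OC[C@@]1(c2ccc(C=O)cc2O[Si](C)(C)C(C)(C)C)CO1
F9 | step 8 | [(2R)-2-{2-[(tert-butyldimethylsilyl)oxy]-4-formylphenyl}oxiran-2-yl]methyl 3-methylbutanoate | CC(C)CC(=O)OC[C@@]1(c2ccc(C=O)cc2O[Si](C)(C)C(C)(C)C)CO1
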